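## Retrosynthetic overview

1. The ring enone is unmasked last by acid hydrolysis of a base-stable 3-ethoxycyclohex-2-enyl carbinol (Stork–Danheiser transposition), so the base-labile ring C–H is never a vinylogous ketone α-proton while the chain is built.
2. The C8=C9 bond comes from a Horner–Wadsworth–Emmons union of a C15 ring phosphonate with a C10 aldehyde ester, itself made by two stabilised Wittig reactions.
3. The ring methyl comes from organocerium addition to the carbonyl of a dimedone-derived vinylogous ester.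
4. The stereocenter and the ring–chain bond come from a proposed enantioconvergent nickel-catalysed alkenylation of a racemic α'-bromo vinylogous ester with a dienylzirconocene.
5. No ring is formed: the single carbocycle is carried intact from dimedone.

Assumption: 5, 11, 12 and 15 are bought as the pure isomers named, and where a carbinol center is made and later destroyed (10, 17, 18) the expected major epimer is drawn.

## Route

Step 1
Reactants: 1 dimedone (5,5-dimethylcyclohexane-1,3-dione)
Product: 2 3-ethoxy-5,5-dimethylcyclohex-2-en-1-one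
Conditions: EtOH, TsOH·H2O (cat.), toluene, reflux, Dean–Stark
Reagents that add atoms: ethanol, CCO
Why: Acid-catalysed enol etherification of the symmetrical 1,3-dione with azeotropic removal of water gives the vinylogous ester, and no stereocenter is involved.

Step 2
Reactants: 2 3-ethoxy-5,5-dimethylcyclohex-2-en-1-one
Product: 4 rac-6-bromo-3-ethoxy-5,5-dimethylcyclohex-2-en-1-one, via lithium dienolate 3 (not isolated)
Conditions: LiN(i-Pr)2, THF, −78 °C; then NBS, −78 °C; H2O quench
Reagents that add atoms: N-bromosuccinimide, O=C1CCC(=O)N1Br; LiN(i-Pr)2, [Li+].CC(C)[N-]C(C)C (supplies only the Li of intermediate 3)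
Why: Kinetic α'-deprotonation of the vinylogous ester (Stork–Danheiser enolate) and electrophilic bromination put bromine on C6; the new center is racemic, which is acceptable because step 5 is stereoconvergent, and HBr loss is blocked by the neighbouring quaternary carbon.

Step 3
Reactants: 5 (2E)-3-methylpent-2-en-4-yn-1-ol
Product: 6 (3E)-5-bromo-3-methylpent-3-en-1-yne
Conditions: PBr3 (0.4 equiv), Et2O, −20 → 0 °C
Reagents that add atoms: phosphorus tribromide, BrP(Br)Br
Why: SN2 bromination of the primary allylic alcohol through its phosphite ester keeps the E geometry and the conjugated enyne.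

Step 4
Reactants: 6 (3E)-5-bromo-3-methylpent-3-en-1-yne
Product: 7 diethyl [(2E)-3-methylpent-2-en-4-yn-1-yl]phosphonate
Conditions: P(OEt)3 (neat), 90 °C, EtBr distilled off
Reagents that add atoms: triethyl phosphite, CCOP(OCC)OCC
Why: Michaelis–Arbuzov reaction of the reactive primary allylic bromide gives the allylic phosphonate with the double bond unchanged.

Step 5
Reactants: 7 diethyl [(2E)-3-methylpent-2-en-4-yn-1-yl]phosphonate; 4 rac-6-bromo-3-ethoxy-5,5-dimethylcyclohex-2-en-1-one
Product: 9 diethyl [(2E,4E)-5-[(1S)-4-ethoxy-6,6-dimethyl-2-oxocyclohex-3-en-1-yl]-3-methylpenta-2,4-dien-1-yl]phosphonate, via dienylzirconocene chloride 8 (not isolated)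
Conditions: 7, Cp2Zr(H)Cl, THF, rt; then 4, NiCl2(MeOCH2CH2OMe) (8 mol %), (S,S)-Ph-BOX [2,2'-(propane-2,2-diyl)bis((4S)-4-phenyl-4,5-dihydrooxazole)] (10 mol %), DME/THF, 10 °C
Reagents that add atoms: Cp2Zr(H)Cl, [H][Zr](Cl)(C1C=CC=C1)C1C=CC=C1 (its Cp2ZrCl unit is held only in intermediate 8; 9 keeps only its hydrogen)
Why: Proposed new method: enantioconvergent nickel/bis(oxazoline)-catalysed alkenylation of a cyclic, neopentylic α'-bromo vinylogous ester. syn-Hydrozirconation of the terminal alkyne gives the (E)-dienylzirconocene 8; a monovalent nickel species abstracts bromine from either enantiomer of 4 to give one planar α-keto radical, which is captured by the chiral alkenylnickel complex formed by Zr-to-Ni transmetalation; C(sp3)–C(sp2) reductive elimination from the resulting trivalent nickel species in the ligand pocket sets the (S) center, forms the ring–chain bond and returns monovalent nickel. No base is present, so the new α-CH center is not epimerised. The closest known reaction type is the nickel/bis(oxazoline)-catalysed stereoconvergent coupling of acyclic racemic α-bromo ketones with alkenylzirconocenes, which has not been shown for cyclic vinylogous esters, for an α-carbon next to a quaternary carbon, or for phosphonate-bearing dienylzirconocenes. The ligand antipode that gives (S)-9 is fixed in a first screen.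

Step 6
Reactants: 9 diethyl [(2E,4E)-5-[(1S)-4-ethoxy-6,6-dimethyl-2-oxocyclohex-3-en-1-yl]-3-methylpenta-2,4-dien-1-yl]phosphonate
Product: 10 diethyl [(2E,4E)-5-[(1S,2S)-4-ethoxy-2-hydroxy-2,6,6-trimethylcyclohex-3-en-1-yl]-3-methylpenta-2,4-dien-1-yl]phosphonate
Conditions: MeLi, CeCl3, THF, −78 °C; aq. NaHCO3 work-up; Et3N-deactivated SiO2
Reagents that add atoms: methyllithium, [Li]C
Why: 1,2-Addition of the weakly basic organocerium reagent (Imamoto conditions, first half of a Stork–Danheiser transposition) to the vinylogous ester carbonyl avoids enolising the adjacent stereocenter; methyl is expected to enter anti to the neighbouring dienyl group, and the new carbinol center is destroyed in step 11, so either epimer serves.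

Step 7
Reactants: 11 (2E)-4,4-dimethoxybut-2-enal; 12 methyl 2-(triphenylphosphoranylidene)propanoate
Product: 13 methyl (2E,4E)-6,6-dimethoxy-2-methylhexa-2,4-dienoate
Conditions: CH2Cl2, rt
Reagents that add atoms: none
Why: Wittig olefination with an ester-stabilised ylide gives the E trisubstituted alkene under neutral conditions and leaves the acetal untouched.

Step 8
Reactants: 13 methyl (2E,4E)-6,6-dimethoxy-2-methylhexa-2,4-dienoate
Product: 14 methyl (2E,4E)-2-methyl-6-oxohexa-2,4-dienoate
Conditions: 1 M aq. HCl, THF, 0 °C → rt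
Reagents that add atoms: water, O
Why: Acid-catalysed acetal hydrolysis frees the dienal without touching the ester or the E,E geometry.

Step 9
Reactants: 14 methyl (2E,4E)-2-methyl-6-oxohexa-2,4-dienoate; 15 2-(triphenylphosphoranylidene)propanal
Product: 16 methyl (2E,4E,6E)-2,7-dimethyl-8-oxoocta-2,4,6-trienoate
Conditions: toluene, 80 °C
Reagents that add atoms: none
Why: Wittig olefination with the formyl-stabilised ylide gives the E α-methyl enal, and the hindered product aldehyde reacts much more slowly than 14, so homologation stops after one unit.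

Step 10
Reactants: 10 diethyl [(2E,4E)-5-[(1S,2S)-4-ethoxy-2-hydroxy-2,6,6-trimethylcyclohex-3-en-1-yl]-3-methylpenta-2,4-dien-1-yl]phosphonate; 16 methyl (2E,4E,6E)-2,7-dimethyl-8-oxoocta-2,4,6-trienoate
Product: 18 methyl (2E,4E,6E,8E,10E,12E)-13-[(1S,2S)-4-ethoxy-2-hydroxy-2,6,6-trimethylcyclohex-3-en-1-yl]-2,7,11-trimethyltrideca-2,4,6,8,10,12-hexaenoate, via disodium alkoxide carbanion 17 (not isolated)
Conditions: NaN(SiMe3)2 (2.1 equiv), THF, −78 °C; then 16, −78 → 0 °C; pH 8 work-up
Reagents that add atoms: NaN(SiMe3)2, [Na+].C[Si](C)(C)[N-][Si](C)(C)C (supplies only the Na of intermediate 17)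
Why: Horner–Wadsworth–Emmons olefination of the phosphonate-stabilised allylic carbanion with the enal forms the new E C8=C9 bond, while the ethoxy-cyclohexenyl carbinol has no acidic ring C–H and is inert to base.

Step 11
Reactants: 18 methyl (2E,4E,6E,8E,10E,12E)-13-[(1S,2S)-4-ethoxy-2-hydroxy-2,6,6-trimethylcyclohex-3-en-1-yl]-2,7,11-trimethyltrideca-2,4,6,8,10,12-hexaenoate
Product: 19 methyl (2E,4E,6E,8E,10E,12E)-2,7,11-trimethyl-13-[(1S)-2,6,6-trimethyl-4-oxocyclohex-2-en-1-yl]trideca-2,4,6,8,10,12-hexaenoate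
Conditions: 0.5 M aq. HCl, THF, 0 °C, 20 min, dark, argon
Reagents that add atoms: water, O
Why: Stork–Danheiser hydrolysis: ionisation of the tertiary allylic alcohol gives an ethoxy-stabilised allyl cation that water captures at the ethoxy carbon, and loss of ethanol gives the transposed 3-methyl enone without touching the ring C–H, so the (S) center set in step 5 is kept.

## Compound list

1 | dimedone (5,5-dimethylcyclohexane-1,3-dione) | CC1(C)CC(=O)CC(=O)C1 | starting material
2 | 3-ethoxy-5,5-dimethylcyclohex-2-en-1-one | CCOC1=CC(=O)CC(C)(C)C1 | intermediate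
3 | lithium 5-ethoxy-3,3-dimethylcyclohexa-1,5-dien-1-olate (formed in the flask) | [Li+].CCOC1=CC([O-])=CC(C)(C)C1 | intermediate
4 | rac-6-bromo-3-ethoxy-5,5-dimethylcyclohex-2-en-1-one | CCOC1=CC(=O)C(Br)C(C)(C)C1 | intermediate
5 | (2E)-3-methylpent-2-en-4-yn-1-ol | C#C/C(C)=C/CO | starting material
6 | (3E)-5-bromo-3-methylpent-3-en-1-yne | C#C/C(C)=C/CBr | intermediate
7 | diethyl [(2E)-3-methylpent-2-en-4-yn-1-yl]phosphonate | C#C/C(C)=C/CP(=O)(OCC)OCC | intermediate
8 | chloridobis(cyclopentadienyl)[(1E,3E)-5-(diethoxyphosphoryl)-3-methylpenta-1,3-dien-1-yl]zirconium (formed in the flask) | Cl[Zr](/C=C/C(C)=C/CP(=O)(OCC)OCC)(C1C=CC=C1)C1C=CC=C1 | intermediate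
9 | diethyl [(2E,4E)-5-[(1S)-4-ethoxy-6,6-dimethyl-2-oxocyclohex-3-en-1-yl]-3-methylpenta-2,4-dien-1-yl]phosphonate | CCOP(=O)(OCC)C/C=C(C)/C=C/[C@@H]1C(=O)C=C(OCC)CC1(C)C | intermediate
10 | diethyl [(2E,4E)-5-[(1S,2S)-4-ethoxy-2-hydroxy-2,6,6-trimethylcyclohex-3-en-1-yl]-3-methylpenta-2,4-dien-1-yl]phosphonate (methyl trans to the side chain) | CCOP(=O)(OCC)C/C=C(C)/C=C/[C@@H]1[C@](C)(O)C=C(OCC)CC1(C)C | intermediate
11 | (2E)-4,4-dimethoxybut-2-enal | COC(OC)/C=C/C=O | starting material
12 | methyl 2-(triphenylphosphoranylidene)propanoate | COC(=O)C(C)=P(c1ccccc1)(c1ccccc1)c1ccccc1 | starting material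
13 | methyl (2E,4E)-6,6-dimethoxy-2-methylhexa-2,4-dienoate | COC(=O)/C(C)=C/C=C/C(OC)OC | intermediate
14 | methyl (2E,4E)-2-methyl-6-oxohexa-2,4-dienoate | COC(=O)/C(C)=C/C=C/C=O | intermediate
15 | 2-(triphenylphosphoranylidene)propanal | CC(C=O)=P(c1ccccc1)(c1ccccc1)c1ccccc1 | starting material
16 | methyl (2E,4E,6E)-2,7-dimethyl-8-oxoocta-2,4,6-trienoate | COC(=O)/C(C)=C/C=C/C=C(C)/C=O | intermediate
17 | disodium salt of 10, alkoxide plus phosphonate-stabilised carbanion (formed in the flask) | [Na+].[Na+].CCOP(=O)(OCC)[CH-]/C=C(C)/C=C/[C@@H]1[C@](C)([O-])C=C(OCC)CC1(C)C | intermediate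
18 | methyl (2E,4E,6E,8E,10E,12E)-13-[(1S,2S)-4-ethoxy-2-hydroxy-2,6,6-trimethylcyclohex-3-en-1-yl]-2,7,11-trimethyltrideca-2,4,6,8,10,12-hexaenoate | COC(=O)/C(C)=C/C=C/C=C(C)/C=C/C=C(C)/C=C/[C@@H]1[C@](C)(O)C=C(OCC)CC1(C)C | intermediate
19 | methyl (2E,4E,6E,8E,10E,12E)-2,7,11-trimethyl-13-[(1S)-2,6,6-trimethyl-4-oxocyclohex-2-en-1-yl]trideca-2,4,6,8,10,12-hexaenoate | COC(=O)/C(C)=C/C=C/C=C(C)/C=C/C=C(C)/C=C/[C@@H]1C(C)=CC(=O)CC1(C)C | target

## Summary

Total step count: 11.
Longest linear sequence: 6 steps (steps 1, 2, 5, 6, 10, 11; the branch 3, 4, 5, 6, 10, 11 is equally long).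

Three steps most likely to fail:

Step 5 (proposed new method). The radical sits next to a quaternary carbon, the enantioselectivity is unknown for this substrate class, and the phosphonate must survive hydrozirconation. The fallback uses known chemistry, sets out from 2 and 7 (by way of 3 and 8) and comes back at 9. Zirconocene 8 is quenched with iodine to give diethyl [(2E,4E)-5-iodo-3-methylpenta-2,4-dien-1-yl]phosphonate F1. Dienolate 3 is transmetalated with ZnCl2 to chlorozinc 5-ethoxy-3,3-dimethylcyclohexa-1,5-dien-1-olate F2, which is too weakly basic to deprotonate the phosphonate. A Negishi-type α-alkenylation of F2 with F1 under Pd(dba)2/P(t-Bu)3 in THF (two-electron enolate cross-coupling) gives racemic diethyl [(2E,4E)-5-(4-ethoxy-6,6-dimethyl-2-oxocyclohex-3-en-1-yl)-3-methylpenta-2,4-dien-1-yl]phosphonate F3. Preparative SFC on a chiral stationary phase separates 9 from diethyl [(2E,4E)-5-[(1R)-4-ethoxy-6,6-dimethyl-2-oxocyclohex-3-en-1-yl]-3-methylpenta-2,4-dien-1-yl]phosphonate F4.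

Step 6. The α-CH of 9 is both α to the carbonyl and allylic, so the organometallic may enolise and epimerise it instead of adding, and carbinol 10 is acid-labile on isolation. The fallback sets out from 9 and comes back at 19. Non-basic carbonyl methylenation with Cp2TiMe2 (toluene, 65 °C, Petasis olefination) gives diethyl [(2E,4E)-5-[(1S)-4-ethoxy-6,6-dimethyl-2-methylidenecyclohex-3-en-1-yl]-3-methylpenta-2,4-dien-1-yl]phosphonate F5, a masked enone with no free hydroxyl. Horner–Wadsworth–Emmons reaction of F5 (NaN(SiMe3)2, one equivalent, THF) with 16 gives methyl (2E,4E,6E,8E,10E,12E)-13-[(1S)-4-ethoxy-6,6-dimethyl-2-methylidenecyclohex-3-en-1-yl]-2,7,11-trimethyltrideca-2,4,6,8,10,12-hexaenoate F6. Dilute aqueous HCl in THF protonates the exocyclic CH2 and hydrolyses the same ethoxy-allyl cation to 19.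

Step 11. The ethoxy-allyl cation could lose the ring C–H instead of taking up water, which would racemise the center or move the double bond into conjugation with the hexaene, and the polyene is acid-sensitive. The fallback sets out from 10 and comes back at 19. 10 is hydrolysed at the C15 stage (0.5 M HCl, THF, 0 °C), where the side chain is only a dienyl phosphonate, to give diethyl [(2E,4E)-3-methyl-5-[(1S)-2,6,6-trimethyl-4-oxocyclohex-2-en-1-yl]penta-2,4-dien-1-yl]phosphonate F7. Luche reduction (NaBH4, CeCl3·7H2O, MeOH, −20 °C) gives diethyl [(2E,4E)-5-[(1S)-4-hydroxy-2,6,6-trimethylcyclohex-2-en-1-yl]-3-methylpenta-2,4-dien-1-yl]phosphonate F8 as a mixture of carbinol epimers, which removes the vinylogous acidity of the ring C–H. Horner–Wadsworth–Emmons reaction of F8 (NaN(SiMe3)2, 2.1 equiv) with 16 gives methyl (2E,4E,6E,8E,10E,12E)-13-[(1S)-4-hydroxy-2,6,6-trimethylcyclohex-2-en-1-yl]-2,7,11-trimethyltrideca-2,4,6,8,10,12-hexaenoate F9. MnO2 (CH2Cl2, rt) oxidises the ring allylic alcohol of both epimers to 19 under neutral conditions.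

## Further compounds

F1 | step 5 | diethyl [(2E,4E)-5-iodo-3-methylpenta-2,4-dien-1-yl]phosphonate | CCOP(=O)(OCC)C/C=C(C)/C=C/I
F2 | step 5 | chlorozinc 5-ethoxy-3,3-dimethylcyclohexa-1,5-dien-1-olate | CCOC1=CC(O[Zn]Cl)=CC(C)(C)C1
F3 | step 5 | racemic diethyl [(2E,4E)-5-(4-ethoxy-6,6-dimethyl-2-oxocyclohex-3-en-1-yl)-3-methylpenta-2,4-dien-1-yl]phosphonate | CCOP(=O)(OCC)C/C=C(C)/C=C/C1C(=O)C=C(OCC)CC1(C)C
F4 | step 5 | diethyl [(2E,4E)-5-[(1R)-4-ethoxy-6,6-dimethyl-2-oxocyclohex-3-en-1-yl]-3-methylpenta-2,4-dien-1-yl]phosphonate | CCOP(=O)(OCC)C/C=C(C)/C=C/[C@H]1C(=O)C=C(OCC)CC1(C)C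
F5 | step 6 | diethyl [(2E,4E)-5-[(1S)-4-ethoxy-6,6-dimethyl-2-methylidenecyclohex-3-en-1-yl]-3-methylpenta-2,4-dien-1-yl]phosphonate | CCOP(=O)(OCC)C/C=C(C)/C=C/[C@@H]1C(=C)C=C(OCC)CC1(C)C
F6 | step 6 | methyl (2E,4E,6E,8E,10E,12E)-13-[(1S)-4-ethoxy-6,6-dimethyl-2-methylidenecyclohex-3-en-1-yl]-2,7,11-trimethyltrideca-2,4,6,8,10,12-hexaenoate | COC(=O)/C(C)=C/C=C/C=C(C)/C=C/C=C(C)/C=C/[C@@H]1C(=C)C=C(OCC)CC1(C)C
F7 | step 11 | diethyl [(2E,4E)-3-methyl-5-[(1S)-2,6,6-trimethyl-4-oxocyclohex-2-en-1-yl]penta-2,4-dien-1-yl]phosphonate | CCOP(=O)(OCC)C/C=C(C)/C=C/[C@@H]1C(C)=CC(=O)CC1(C)C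
F8 | step 11 | diethyl [(2E,4E)-5-[(1S)-4-hydroxy-2,6,6-trimethylcyclohex-2-en-1-yl]-3-methylpenta-2,4-dien-1-yl]phosphonate (carbinol epimers) | CCOP(=O)(OCC)C/C=C(C)/C=C/[C@@H]1C(C)=CC(O)CC1(C)C
F9 | step 11 | methyl (2E,4E,6E,8E,10E,12E)-13-[(1S)-4-hydroxy-2,6,6-trimethylcyclohex-2-en-1-yl]-2,7,11-trimethyltrideca-2,4,6,8,10,12-hexaenoate (carbinol epimers) | COC(=O)/C(C)=C/C=C/C=C(C)/C=C/C=C(C)/C=C/[C@@H]1C(C)=CC(O)CC1(C)C
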